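The 2,4-disubstituted furan is disconnected at its O1–C5 bond. Ring atoms O1, C2–H, C3 (bearing the carbinol carbon), C4–H and C5 (bearing the arene) are mapped onto a 3-alkyne-1,2-diol: the primary hydroxyl becomes O1, the tertiary carbinol carbon becomes C3 and the aryl alkyne becomes C4–C5. One π-acid-catalysed operation closes the ring 5-endo-dig and aromatises it by loss of water, leaving the adjacent silyloxy stereocentre untouched. The precursor diol carries a 2,5-dimethoxyphenyl alkyne and the (R)-configured TBS-protected carbinol taken from methyl (R)-glycidate; both epimers at the tertiary carbon converge. Desilylation, acylation and oxidative demethylation then deliver the quinone.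

Key step: step 7

Remark: the stereocentre is bought at the ester oxidation level so that the ynone is reached through a Weinreb amide without protecting-group or redox steps; (i-PrO)Me2SiCH2MgCl is assumed to be a solution prepared beforehand from the commercial chlorosilane and Mg.

Step 1
Reactants: 1 methyl (2R)-oxirane-2-carboxylate; 2 2-methylprop-1-enylmagnesium bromide
Product: 3 methyl (2R)-2-hydroxy-5-methylhex-4-enoate
Conditions: CuBr·SMe2 (10 mol%), THF, −78 → −40 °C
Reagents that add atoms: none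
Why: Copper-catalysed Grignard opening of a terminal epoxide (cuprate SN2 at the unsubstituted C3) should outrun addition to the ester at low temperature, and because C2 is not a reacting centre the (R)-configuration of the purchased glycidate becomes the carbinol stereocentre of the target.

Step 2
Reactants: 3 methyl (2R)-2-hydroxy-5-methylhex-4-enoate
Product: 4 methyl (2R)-2-{[tert-butyl(dimethyl)silyl]oxy}-5-methylhex-4-enoate
Conditions: TBSCl, imidazole, DMF, rt
Reagents that add atoms: tert-butyldimethylsilyl chloride, CC(C)(C)[Si](C)(C)Cl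
Why: Standard silylation of a secondary α-hydroxy ester blocks the secondary oxygen, so that later only the primary hydroxyl can attack the alkyne.

Step 3
Reactants: 4 methyl (2R)-2-{[tert-butyl(dimethyl)silyl]oxy}-5-methylhex-4-enoate
Product: 5 (2R)-2-{[tert-butyl(dimethyl)silyl]oxy}-N-methoxy-N,5-dimethylhex-4-enamide
Conditions: MeNH(OMe)·HCl, i-PrMgCl, THF, −20 → 0 °C
Reagents that add atoms: N,O-dimethylhydroxylamine hydrochloride, CNOC.Cl
Why: Aminolysis of the methyl ester by the chloromagnesium amide of N,O-dimethylhydroxylamine (Weinreb amide formation) proceeds at low temperature and should not enolise the α-silyloxy centre.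

Step 4
Reactants: 6 2,5-dimethoxybenzaldehyde
Product: 7 2-ethynyl-1,4-dimethoxybenzene
Conditions: dimethyl (1-diazo-2-oxopropyl)phosphonate, K2CO3, MeOH, rt
Reagents that add atoms: dimethyl (1-diazo-2-oxopropyl)phosphonate, CC(=O)C(=[N+]=[N-])P(=O)(OC)OC
Why: Ohira–Bestmann homologation converts an aryl aldehyde into the terminal alkyne in one operation under carbonate/methanol conditions that the methyl ethers tolerate.

Step 5
Reactants: 7 2-ethynyl-1,4-dimethoxybenzene; 5 (2R)-2-{[tert-butyl(dimethyl)silyl]oxy}-N-methoxy-N,5-dimethylhex-4-enamide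
Product: 9 (4R)-4-{[tert-butyl(dimethyl)silyl]oxy}-1-(2,5-dimethoxyphenyl)-7-methyloct-6-en-1-yn-3-one, via lithium acetylide 8 (not isolated)
Conditions: n-BuLi, THF, −78 °C; then 5, −78 → 0 °C
Reagents that add atoms: none
Why: Acylation of a lithium acetylide by a Weinreb amide stops at the ketone because the chelated tetrahedral adduct survives until work-up, and the non-enolising conditions should keep the α-stereocentre intact.

Step 6
Reactants: 9 (4R)-4-{[tert-butyl(dimethyl)silyl]oxy}-1-(2,5-dimethoxyphenyl)-7-methyloct-6-en-1-yn-3-one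
Product: 11 (3R)-3-{[tert-butyl(dimethyl)silyl]oxy}-2-[(2,5-dimethoxyphenyl)ethynyl]-6-methylhept-5-ene-1,2-diol (both C2 epimers), via β-hydroxysilane 10 (not isolated)
Conditions: (i-PrO)Me2SiCH2MgCl, THF, −78 → 0 °C; then 30% H2O2, KF, KHCO3, THF/MeOH, rt
Reagents that add atoms: (isopropoxydimethylsilyl)methylmagnesium chloride, CC(C)O[Si](C)(C)C[Mg]Cl; hydrogen peroxide, OO
Why: Nucleophilic hydroxymethylation, in which the (alkoxysilyl)methyl Grignard reagent adds 1,2 to the ynone carbonyl and Tamao oxidation turns C–Si into C–OH under bicarbonate buffering that should spare alkene, alkyne and TBS ether; the new tertiary centre forms as both epimers, which does not matter because it becomes sp2 in step 7.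

Step 7
Reactants: 11 (3R)-3-{[tert-butyl(dimethyl)silyl]oxy}-2-[(2,5-dimethoxyphenyl)ethynyl]-6-methylhept-5-ene-1,2-diol
Product: 13 tert-butyl{[(1R)-1-[5-(2,5-dimethoxyphenyl)furan-3-yl]-4-methylpent-3-en-1-yl]oxy}dimethylsilane, via hydroxydihydrofuran 12 (not isolated)
Conditions: [(t-Bu)2(2-biphenylyl)P]AuCl (2 mol%), AgOTf (2 mol%), 4 Å MS, THF, 0 °C
Reagents that add atoms: none
Why: The cationic monovalent gold centre π-activates the aryl alkyne, the primary hydroxyl adds anti to the aryl-bearing carbon and protodeauration gives 3-hydroxy-2,3-dihydrofuran 12, whose tertiary hydroxyl is then lost as water with aromatisation. The closest known reaction type is the gold- or silver-catalysed dehydrative cycloisomerisation of 3-alkyne-1,2-diols to furans. The furan ring closes in 5-endo-dig mode by formation of the O1–C5 bond. No stereocentre is created: the carbinol centre from step 1 is a spectator under the near-neutral conditions, and the stereogenic tertiary carbon is destroyed, so both C2 epimers of 11 converge. The step needs chemoselectivity for the hydroxyl over the 1,6-related prenyl alkene, which the adjacent CH2OH group, the low catalyst loading and coordinating THF at 0 °C should secure. It also needs regioselectivity for C5, which is fixed by the two-atom tether (only the 5-endo closure is feasible) and reinforced by the electron-rich arene polarising the alkyne towards attack at its own carbon.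

Step 8
Reactants: 13 tert-butyl{[(1R)-1-[5-(2,5-dimethoxyphenyl)furan-3-yl]-4-methylpent-3-en-1-yl]oxy}dimethylsilane
Product: 14 (1R)-1-[5-(2,5-dimethoxyphenyl)furan-3-yl]-4-methylpent-3-en-1-ol
Conditions: Bu4NF, THF, 0 °C → rt
Reagents that add atoms: none
Why: Fluoride-mediated cleavage of a secondary TBS ether is a basic process that cannot ionise the furylic C–O bond, so the configuration should be retained.

Step 9
Reactants: 14 (1R)-1-[5-(2,5-dimethoxyphenyl)furan-3-yl]-4-methylpent-3-en-1-ol; 15 3-methylbutanoyl chloride (isovaleryl chloride)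
Product: 16 (1R)-1-[5-(2,5-dimethoxyphenyl)furan-3-yl]-4-methylpent-3-en-1-yl 3-methylbutanoate
Conditions: Et3N, DMAP (cat.), CH2Cl2, 0 °C
Reagents that add atoms: none
Why: DMAP-catalysed acylation of a secondary alcohol by an acid chloride takes place at oxygen with retention of configuration.

Step 10
Reactants: 16 (1R)-1-[5-(2,5-dimethoxyphenyl)furan-3-yl]-4-methylpent-3-en-1-yl 3-methylbutanoate
Product: 17 (1R)-1-[5-(3,6-dioxocyclohexa-1,4-dien-1-yl)furan-3-yl]-4-methylpent-3-en-1-yl 3-methylbutanoate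
Conditions: (NH4)2Ce(NO3)6, MeCN/H2O, 0 °C, short reaction time
Reagents that add atoms: water, O
Why: Oxidative demethylation of a 1,4-dimethoxyarene by tetravalent cerium (two single-electron oxidations, water addition at the ipso carbons and loss of methanol) is fast at 0 °C and is kept brief so that furan, prenyl alkene and furylic ester should be left alone.

Compound list

1 | methyl (2R)-oxirane-2-carboxylate (methyl (R)-glycidate) | COC(=O)[C@H]1CO1 | starting material
2 | 2-methylprop-1-enylmagnesium bromide | CC(C)=C[Mg]Br | starting material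
3 | methyl (2R)-2-hydroxy-5-methylhex-4-enoate | CC(C)=CC[C@@H](O)C(=O)OC | intermediate
4 | methyl (2R)-2-{[tert-butyl(dimethyl)silyl]oxy}-5-methylhex-4-enoate | CC(C)=CC[C@@H](O[Si](C)(C)C(C)(C)C)C(=O)OC | intermediate
5 | (2R)-2-{[tert-butyl(dimethyl)silyl]oxy}-N-methoxy-N,5-dimethylhex-4-enamide | CC(C)=CC[C@@H](O[Si](C)(C)C(C)(C)C)C(=O)N(C)OC | intermediate
6 | 2,5-dimethoxybenzaldehyde | COc1ccc(OC)c(C=O)c1 | starting material
7 | 2-ethynyl-1,4-dimethoxybenzene | C#Cc1cc(OC)ccc1OC | intermediate
8 | lithium (2,5-dimethoxyphenyl)acetylide | [Li]C#Cc1cc(OC)ccc1OC | intermediate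
9 | (4R)-4-{[tert-butyl(dimethyl)silyl]oxy}-1-(2,5-dimethoxyphenyl)-7-methyloct-6-en-1-yn-3-one | CC(C)=CC[C@@H](O[Si](C)(C)C(C)(C)C)C(=O)C#Cc1cc(OC)ccc1OC | intermediate
10 | (3R)-3-{[tert-butyl(dimethyl)silyl]oxy}-2-[(2,5-dimethoxyphenyl)ethynyl]-1-[dimethyl(propan-2-yloxy)silyl]-6-methylhept-5-en-2-ol (both C2 epimers) | CC(C)=CC[C@@H](O[Si](C)(C)C(C)(C)C)C(O)(C[Si](C)(C)OC(C)C)C#Cc1cc(OC)ccc1OC | intermediate
11 | (3R)-3-{[tert-butyl(dimethyl)silyl]oxy}-2-[(2,5-dimethoxyphenyl)ethynyl]-6-methylhept-5-ene-1,2-diol (both C2 epimers) | CC(C)=CC[C@@H](O[Si](C)(C)C(C)(C)C)C(O)(CO)C#Cc1cc(OC)ccc1OC | intermediate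
12 | 3-[(1R)-1-{[tert-butyl(dimethyl)silyl]oxy}-4-methylpent-3-en-1-yl]-5-(2,5-dimethoxyphenyl)-2,3-dihydrofuran-3-ol (both C3 epimers) | CC(C)=CC[C@@H](O[Si](C)(C)C(C)(C)C)C1(O)COC(c2cc(OC)ccc2OC)=C1 | intermediate
13 | tert-butyl{[(1R)-1-[5-(2,5-dimethoxyphenyl)furan-3-yl]-4-methylpent-3-en-1-yl]oxy}dimethylsilane | CC(C)=CC[C@@H](O[Si](C)(C)C(C)(C)C)c1coc(-c2cc(OC)ccc2OC)c1 | intermediate
14 | (1R)-1-[5-(2,5-dimethoxyphenyl)furan-3-yl]-4-methylpent-3-en-1-ol | CC(C)=CC[C@@H](O)c1coc(-c2cc(OC)ccc2OC)c1 | intermediate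
15 | 3-methylbutanoyl chloride (isovaleryl chloride) | CC(C)CC(Cl)=O | starting material
16 | (1R)-1-[5-(2,5-dimethoxyphenyl)furan-3-yl]-4-methylpent-3-en-1-yl 3-methylbutanoate | CC(C)=CC[C@@H](OC(=O)CC(C)C)c1coc(-c2cc(OC)ccc2OC)c1 | intermediate
17 | (1R)-1-[5-(3,6-dioxocyclohexa-1,4-dien-1-yl)furan-3-yl]-4-methylpent-3-en-1-yl 3-methylbutanoate | CC(C)=CC[C@@H](OC(=O)CC(C)C)c1coc(C2=CC(=O)C=CC2=O)c1 | target

Total steps: 10. Longest linear sequence: 9 steps (steps 1, 2, 3, 5, 6, 7, 8, 9, 10).

Steps most likely to fail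

Step 7. The cationic gold centre may engage the 1,6-related prenyl alkene (enyne cycloisomerisation), or ionise the tertiary propargylic hydroxyl (Meyer–Schuster-type rearrangement), before the primary hydroxyl closes the ring. The fallback sets out from ynone 9 and comes back at furan 13. Methylene transfer from dimethylsulfonium methylide (Me3S+ I−, KN(SiMe3)2, THF, −10 °C; Corey–Chaykovsky epoxidation) gives the alkynyl oxirane tert-butyl{[(1R)-1-{2-[(2,5-dimethoxyphenyl)ethynyl]oxiran-2-yl}-4-methylpent-3-en-1-yl]oxy}dimethylsilane F1. AgOTf and p-TsOH (both catalytic, CH2Cl2/MeOH, rt) should then convert it into 13 by methanolysis of the oxirane at the propargylic carbon, silver-promoted 5-endo-dig attack of the freed primary hydroxyl and loss of methanol. Monovalent silver does not trigger enyne skeletal rearrangement, and no free tertiary carbinol is exposed to a strong π-acid.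

Step 10. Single-electron oxidation may spread from the dimethoxyarene to the conjugated, electron-rich furan (oxidative ring opening), or the acidic aqueous medium may solvolyse the furylic ester. The fallback makes the last oxidation phenol-directed; it sets out from Weinreb amide 5 and comes back at target 17.
- Purchased 5-hydroxy-2-methoxybenzaldehyde is O-allylated (allyl bromide, K2CO3, DMF) to 2-methoxy-5-(prop-2-en-1-yloxy)benzaldehyde F2.
- Homologation as in step 4 gives 2-ethynyl-1-methoxy-4-(prop-2-en-1-yloxy)benzene F3.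
- Its lithium acetylide and 5, as in step 5, give (4R)-4-{[tert-butyl(dimethyl)silyl]oxy}-1-[2-methoxy-5-(prop-2-en-1-yloxy)phenyl]-7-methyloct-6-en-1-yn-3-one F4.
- Hydroxymethylation as in step 6 gives (3R)-3-{[tert-butyl(dimethyl)silyl]oxy}-2-{[2-methoxy-5-(prop-2-en-1-yloxy)phenyl]ethynyl}-6-methylhept-5-ene-1,2-diol F5.
- Cycloisomerisation as in step 7 gives tert-butyl{[(1R)-1-{5-[2-methoxy-5-(prop-2-en-1-yloxy)phenyl]furan-3-yl}-4-methylpent-3-en-1-yl]oxy}dimethylsilane F6.
- Bu4NF gives (1R)-1-{5-[2-methoxy-5-(prop-2-en-1-yloxy)phenyl]furan-3-yl}-4-methylpent-3-en-1-ol F7.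
- Acylation with 15 gives (1R)-1-{5-[2-methoxy-5-(prop-2-en-1-yloxy)phenyl]furan-3-yl}-4-methylpent-3-en-1-yl 3-methylbutanoate F8.
- Pd(PPh3)4 with morpholine (THF, rt) removes the allyl group to give (1R)-1-[5-(5-hydroxy-2-methoxyphenyl)furan-3-yl]-4-methylpent-3-en-1-yl 3-methylbutanoate F9.
- PhI(OAc)2 in MeCN/H2O at 0 °C oxidises this 4-methoxyphenol to quinone 17. The oxidant is bound at the phenol oxygen, water adds para and methanol is lost, so furan and alkene should not be addressed.

Step 6. The basic Grignard reagent may enolise the α-silyloxy ynone or add in conjugate fashion, and the bicarbonate/peroxide stage may induce silyl migration from the secondary oxygen to a neighbouring hydroxyl. The fallback reverses the order of the two carbonyl additions; it sets out from Weinreb amide 5 and comes back at diol 11. [(4-Methoxyphenyl)methoxy]methyllithium (from Bu3SnCH2OCH2C6H4OMe and n-BuLi, THF, −78 °C) acylated by 5 gives (3R)-3-{[tert-butyl(dimethyl)silyl]oxy}-1-[(4-methoxyphenyl)methoxy]-6-methylhept-5-en-2-one F10. The non-basic, 1,2-selective cerium acetylide made from 8 and CeCl3 (THF, −78 °C) then gives (3R)-3-{[tert-butyl(dimethyl)silyl]oxy}-2-[(2,5-dimethoxyphenyl)ethynyl]-1-[(4-methoxyphenyl)methoxy]-6-methylhept-5-en-2-ol F11. 2,3-Dichloro-5,6-dicyano-1,4-benzoquinone in wet CH2Cl2 at 0 °C cleaves the 4-methoxybenzyl ether and returns diol 11.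

Further compounds

F1 | step 7 | tert-butyl{[(1R)-1-{2-[(2,5-dimethoxyphenyl)ethynyl]oxiran-2-yl}-4-methylpent-3-en-1-yl]oxy}dimethylsilane (both oxirane epimers) | CC(C)=CC[C@@H](O[Si](C)(C)C(C)(C)C)C1(CO1)C#Cc1cc(OC)ccc1OC
F2 | step 10 | 2-methoxy-5-(prop-2-en-1-yloxy)benzaldehyde | COc1ccc(OCC=C)cc1C=O
F3 | step 10 | 2-ethynyl-1-methoxy-4-(prop-2-en-1-yloxy)benzene | C#Cc1cc(OCC=C)ccc1OC
F4 | step 10 | (4R)-4-{[tert-butyl(dimethyl)silyl]oxy}-1-[2-methoxy-5-(prop-2-en-1-yloxy)phenyl]-7-methyloct-6-en-1-yn-3-one | CC(C)=CC[C@@H](O[Si](C)(C)C(C)(C)C)C(=O)C#Cc1cc(OCC=C)ccc1OC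
F5 | step 10 | (3R)-3-{[tert-butyl(dimethyl)silyl]oxy}-2-{[2-methoxy-5-(prop-2-en-1-yloxy)phenyl]ethynyl}-6-methylhept-5-ene-1,2-diol (both C2 epimers) | CC(C)=CC[C@@H](O[Si](C)(C)C(C)(C)C)C(O)(CO)C#Cc1cc(OCC=C)ccc1OC
F6 | step 10 | tert-butyl{[(1R)-1-{5-[2-methoxy-5-(prop-2-en-1-yloxy)phenyl]furan-3-yl}-4-methylpent-3-en-1-yl]oxy}dimethylsilane | CC(C)=CC[C@@H](O[Si](C)(C)C(C)(C)C)c1coc(-c2cc(OCC=C)ccc2OC)c1
F7 | step 10 | (1R)-1-{5-[2-methoxy-5-(prop-2-en-1-yloxy)phenyl]furan-3-yl}-4-methylpent-3-en-1-ol | CC(C)=CC[C@@H](O)c1coc(-c2cc(OCC=C)ccc2OC)c1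
F8 | step 10 | (1R)-1-{5-[2-methoxy-5-(prop-2-en-1-yloxy)phenyl]furan-3-yl}-4-methylpent-3-en-1-yl 3-methylbutanoate | CC(C)=CC[C@@H](OC(=O)CC(C)C)c1coc(-c2cc(OCC=C)ccc2OC)c1
F9 | step 10 | (1R)-1-[5-(5-hydroxy-2-methoxyphenyl)furan-3-yl]-4-methylpent-3-en-1-yl 3-methylbutanoate | CC(C)=CC[C@@H](OC(=O)CC(C)C)c1coc(-c2cc(O)ccc2OC)c1
F10 | step 6 | (3R)-3-{[tert-butyl(dimethyl)silyl]oxy}-1-[(4-methoxyphenyl)methoxy]-6-methylhept-5-en-2-one | CC(C)=CC[C@@H](O[Si](C)(C)C(C)(C)C)C(=O)COCc1ccc(OC)cc1
F11 | step 6 | (3R)-3-{[tert-butyl(dimethyl)silyl]oxy}-2-[(2,5-dimethoxyphenyl)ethynyl]-1-[(4-methoxyphenyl)methoxy]-6-methylhept-5-en-2-ol (both C2 epimers) | CC(C)=CC[C@@H](O[Si](C)(C)C(C)(C)C)C(O)(COCc1ccc(OC)cc1)C#Cc1cc(OC)ccc1OC
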